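**Retrosynthetic overview**
1. Feature: ring A (C1, C10, C11, C12, C13, C14) carries C9 on C10, a methyl on each carbon flanking C10 (C15 on C1, C20 on C11), oxygen on C14 and its only alkene at C11=C12. This is the 1,4-dihydro pattern of a 3-oxygenated 2,6-dimethylbenzoic acid, so ring A is taken from that arene by Birch reduction.
2. The ten-membered ring (C1 to C10) is opened at C4–C5 (B-alkyl Suzuki–Miyaura coupling of the C3=C4 vinyl group with a C5 alkenyl iodide). The gamma-lactone (C7, C8, C17, C19, O) is opened at C8–C17 (intramolecular Reformatsky reaction).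
3. Chain bonds: C6–C7 (acetylide plus Weinreb amide), C8–C9 (dithiane ester enolate plus C9 aldehyde), C1–C2 (Mukaiyama aldol of the Birch silyl enol ether with acrolein).
4. Ring order: ring A first (from the arene), the gamma-lactone second, the ten-membered carbocycle last; the acetonide is only a protecting ring.

Key step: step 5

**Remarks**
- Briarane numbering is used throughout: C15 is the methyl on C1, C16 the carbon on C5, C18 the methyl on C17, C19 the lactone carbonyl, C20 the methyl on C11. The target is 1S,2R,7S,8R,9R,10S,14S,17R, with C16 trans to C7 across C5=C6 (C4 and C7 cis in the ring).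
- The amine enantiomer in step 6 is chosen so that the less soluble 1-phenylethylammonium salt of the Birch acid is the one of the (1S)-acid.
- 2-Bromopropanoyl bromide is used racemic; its stereocentre is erased in the zinc enolate of step 20.

**Route**

Step 1
Reactants: 1 2,6-dimethylbenzoic acid
Product: 2 2,6-dimethyl-3-nitrobenzoic acid
Conditions: HNO3, conc. H2SO4, 0 °C
Reagents that add atoms: nitric acid, O[N+](=O)[O-]
Why: Electrophilic aromatic nitration should go to C3 (equivalent to C5), which is ortho to one methyl, para to the other and meta to the carboxyl group, so all three substituents direct to the same position.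

Step 2
Reactants: 2 2,6-dimethyl-3-nitrobenzoic acid
Product: 3 3-amino-2,6-dimethylbenzoic acid
Conditions: H2 (1 atm), 10% Pd/C, MeOH, rt
Reagents that add atoms: none
Why: Catalytic hydrogenation of a nitroarene to the aniline is reliable here because nothing else in the molecule is reducible under these conditions.

Step 3
Reactants: 3 3-amino-2,6-dimethylbenzoic acid
Product: 5 3-hydroxy-2,6-dimethylbenzoic acid, via diazonium hydrogensulfate 4 (not isolated)
Conditions: NaNO2, aq. H2SO4, 0–5 °C; then added to hot dilute H2SO4, 90 °C
Reagents that add atoms: water, O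
Why: Diazotisation followed by thermal hydrolysis of the arenediazonium salt is the standard aniline-to-phenol exchange, and the acid and methyl groups are inert to it.

Step 4
Reactants: 5 3-hydroxy-2,6-dimethylbenzoic acid
Product: 7 3-(tert-butyldimethylsilyloxy)-2,6-dimethylbenzoic acid, via bis-silylated acid 6 (not isolated)
Conditions: TBSCl (2.5 equiv), imidazole, DMF, rt; then AcOH/THF/H2O, rt
Reagents that add atoms: tert-butyldimethylsilyl chloride, C[Si](C)(Cl)C(C)(C)C
Why: Silylation caps both the phenol and the carboxyl group, and the silyl ester is hydrolysed under mild aqueous acid far faster than the aryl silyl ether, so only the phenol stays protected.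

Step 5
Reactants: 7 3-(tert-butyldimethylsilyloxy)-2,6-dimethylbenzoic acid
Product: 9 racemic 3-(tert-butyldimethylsilyloxy)-2,6-dimethylcyclohexa-2,5-diene-1-carboxylic acid, via dilithium carboxylate dienolate 8 (not isolated)
Conditions: Li (4 equiv), NH3(l)/THF, t-BuOH (2 equiv), −78 °C; solid NH4Cl; NH3 evaporated; cold aq. NaH2PO4 (pH 4–5)/Et2O, crude acid used at once
Reagents that add atoms: none
Why: Two single-electron transfers from lithium, each followed by a protonation, do the work: the carboxylate-bearing arene takes up an electron, the radical anion is protonated para to the carboxylate (the future C13), a second electron gives the carboxylate dienolate 8, which persists in ammonia and is protonated at its alpha carbon (the future C10) when NH4Cl is added. The closest known reactions are the Birch reduction of benzoic acids to cyclohexa-2,5-diene-1-carboxylic acids and that of aryl silyl ethers to silyl enol ethers, which here call for one and the same product. No ring is closed, since the benzene ring itself becomes ring A, now with the C11=C12 alkene in place, C9 on the C10 methine and a tetrasubstituted C1=C14 silyl enol ether of fixed regiochemistry. The only new stereocentre, C10, forms without control and the racemate is resolved in step 6. The selectivity needed is protonation at C10 and C13 alone, and the substrate secures it because the carboxylate directs to its ipso and para carbons while the silyloxy- and methyl-bearing carbons, as donor-substituted positions, stay sp2; a limited excess of lithium and the low temperature guard against over-reduction and loss of the silyl group. The enol ether made this way is the C1 enolate equivalent that a C14 ketone could not supply, as that ketone would enolise towards the allylic C13 methylene.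

Step 6
Reactants: 9 racemic 3-(tert-butyldimethylsilyloxy)-2,6-dimethylcyclohexa-2,5-diene-1-carboxylic acid
Product: 10 1-phenylethylammonium (1S)-3-(tert-butyldimethylsilyloxy)-2,6-dimethylcyclohexa-2,5-diene-1-carboxylate
Conditions: 1-phenylethylamine (1.0 equiv; the enantiomer that crystallises with the (1S)-acid), MTBE/heptane, −20 °C, argon; salt recrystallised to constant rotation
Reagents that add atoms: 1-phenylethylamine, CC(N)c1ccccc1
Why: Classical resolution by crystallisation of diastereomeric ammonium carboxylates should fix C10 (10S in target numbering), because the C10–H of a carboxylate salt is not acidic enough to racemise and the aprotic solvent spares the silyl enol ether.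

Step 7
Reactants: 10 1-phenylethylammonium (1S)-3-(tert-butyldimethylsilyloxy)-2,6-dimethylcyclohexa-2,5-diene-1-carboxylate
Product: 12 methyl (1S)-3-(tert-butyldimethylsilyloxy)-2,6-dimethylcyclohexa-2,5-diene-1-carboxylate, via free (1S)-acid 11 (not isolated)
Conditions: Et2O/cold aq. NaH2PO4 (pH 4–5); organic phase dried; CH2N2, Et2O, 0 °C
Reagents that add atoms: diazomethane, C=[N+]=[N-]
Why: Partition at pH 4–5 frees the acid without hydrolysing the enol ether, and esterification with diazomethane is neutral and base-free, so the doubly allylic C10–H is neither epimerised nor moved into conjugation.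

Step 8
Reactants: 12 methyl (1S)-3-(tert-butyldimethylsilyloxy)-2,6-dimethylcyclohexa-2,5-diene-1-carboxylate, 13 acrolein
Product: 14 methyl (1S,6S)-6-[(1R)-1-hydroxyprop-2-en-1-yl]-2,6-dimethyl-5-oxocyclohex-2-ene-1-carboxylate
Conditions: BF3·OEt2 (1.1 equiv), CH2Cl2, −78 °C (aldehyde precomplexed); aq. NaHCO3 quench at −78 °C
Reagents that add atoms: none
Why: A Mukaiyama aldol addition of the tetrasubstituted silyl enol ether to BF3-activated acrolein (1,2-addition) should build quaternary C1 and the C1–C2 bond; the electrophile should enter anti to the pseudo-axial C10 ester (C2 trans to C9), and the open antiperiplanar transition state should place the vinyl group next to the C1 methyl rather than next to ring carbon C10, which gives the 2R carbinol.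

Step 9
Reactants: 14 methyl (1S,6S)-6-[(1R)-1-hydroxyprop-2-en-1-yl]-2,6-dimethyl-5-oxocyclohex-2-ene-1-carboxylate
Product: 16 methyl (1S,5S,6R)-5-hydroxy-6-[(1R)-1-hydroxyprop-2-en-1-yl]-2,6-dimethylcyclohex-2-ene-1-carboxylate (2,14-syn-diol), via diethylboron chelate 15 (not isolated)
Conditions: Et2BOMe (1.1 equiv), THF/MeOH 4:1, −78 °C; NaBH4, −78 °C; AcOH; evaporation from MeOH
Reagents that add atoms: none
Why: In the Narasaka–Prasad reduction the dialkylboron bridges O2 and the C14 carbonyl and external hydride should attack from the ring face away from the C2 side chain (also the face of the small C15 methyl), giving the 2,14-syn-diol with O14 cis to C2 and leaving the ester untouched at −78 °C.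

Step 10
Reactants: 16 2,14-syn-diol methyl ester
Product: 17 2,14-O-isopropylidene acetal of 16 (1,3-dioxane cis-fused to ring A at C1–C14; methyl ester and C3=C4 vinyl retained)
Conditions: 2,2-dimethoxypropane, PPTS (cat.), CH2Cl2, rt
Reagents that add atoms: 2,2-dimethoxypropane, COC(C)(C)OC
Why: Acid-catalysed transketalisation of a syn-1,3-diol gives the six-membered acetonide readily and masks both hydroxyls until the end of the route.

Step 11
Reactants: 17 acetonide methyl ester
Product: 18 C9 primary alcohol (CO2Me of 17 reduced to CH2OH)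
Conditions: i-Bu2AlH (2.5 equiv), CH2Cl2, −78 to −20 °C; aq. potassium sodium tartrate
Reagents that add atoms: none
Why: Hydride reduction of the ester with i-Bu2AlH gives the primary alcohol under non-basic conditions, so the allylic C10 stereocentre is not disturbed.

Step 12
Reactants: 18 C9 primary alcohol
Product: 19 C9 aldehyde (formyl group on C10 of the acetonide-protected ring A)
Conditions: Dess–Martin periodinane, NaHCO3, CH2Cl2, 0 °C; short silica plug, used at once
Reagents that add atoms: none
Why: The buffered Dess–Martin oxidation is neutral, which should keep the beta,gamma-unsaturated aldehyde from epimerising at C10 or slipping into conjugation before it is used.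

Step 13
Reactants: 19 C9 aldehyde, 20 ethyl 1,3-dithiane-2-carboxylate
Product: 22 ethyl 2-[(R)-hydroxy(ring A)methyl]-1,3-dithiane-2-carboxylate (C9 carbinol with C8 as the dithiane carbon and C7 as the ester carbon), via lithium enolate 21 (not isolated)
Conditions: LiN(i-Pr)2 (1.5 equiv), THF, −78 °C; then 19, −78 °C; aq. NH4Cl quench at −78 °C
Reagents that add atoms: none
Why: Aldol-type addition of the lithiated dithiane ester (an acyl-anion equivalent) brings in C8 and C7 together, and Felkin–Anh control with quaternary C1 as the large group anti to the nucleophile and attack past H10 should give the 9R carbinol; the cold quench limits retro-aldol reversal.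

Step 14
Reactants: 22 C9 carbinol dithiane ester
Product: 23 O9 tert-butyldimethylsilyl ether of 22
Conditions: TBSOTf (1.5 equiv), 2,6-lutidine, CH2Cl2, −78 to 0 °C
Reagents that add atoms: tert-butyldimethylsilyl triflate, C[Si](C)(OS(=O)(=O)C(F)(F)F)C(C)(C)C
Why: Silyl triflate silylation copes with the hindered secondary alcohol, blocks retro-aldol cleavage and keeps O9 distinct from the hydroxyls that are acetylated at the end.

Step 15
Reactants: 23 O9-silylated dithiane ethyl ester
Product: 24 N-methoxy-N-methylamide (Weinreb amide) of 23 at C7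
Conditions: MeNH(OMe)·HCl (4 equiv), i-PrMgCl (8 equiv), THF, −20 to 0 °C
Reagents that add atoms: N,O-dimethylhydroxylamine hydrochloride, CNOC.Cl
Why: Aminolysis of the ester by the magnesium amide gives the Weinreb amide, helped by the inductive activation of the ester carbonyl by the two alpha sulfur atoms.

Step 16
Reactants: 24 C7 Weinreb amide, 25 4-methoxybenzyl propargyl ether
Product: 27 C7 ynone (C16 as OPMB; C5≡C6; C8 dithiane; O9 TBS), via lithium acetylide 26 (not isolated)
Conditions: n-BuLi, THF, −78 °C; then 24, −78 to −20 °C; inverse quench into cold aq. NH4Cl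
Reagents that add atoms: none
Why: Acetylide addition to a Weinreb amide stops at the chelated tetrahedral intermediate, so the ynone (C6–C7 bond) is released only on the cold quench and over-addition or amine conjugate addition is avoided.

Step 17
Reactants: 27 C7 ynone
Product: 28 (7S)-propargylic alcohol (dithiane at C8 intact)
Conditions: (R)-2-methyl-CBS-oxazaborolidine (1 equiv), catecholborane, toluene, −78 °C
Reagents that add atoms: none
Why: In the Corey–Bakshi–Shibata reduction the slim alkyne is the small group and the dithiane-bearing quaternary carbon the large one, so the (R)-catalyst should deliver hydride to the face that gives the 7S alcohol, while catecholborane at −78 °C leaves the vinyl group unhydroborated.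

Step 18
Reactants: 28 (7S)-propargylic alcohol, 29 2-bromopropanoyl bromide (racemic)
Product: 30 O7 2-bromopropanoate of 28 (epimers at the bromide carbon)
Conditions: pyridine, DMAP (cat.), CH2Cl2, −20 to 0 °C
Reagents that add atoms: none
Why: Acylation of the secondary alcohol with the acid bromide installs C17, C18 and C19 on O7, and the mixed configuration at the bromide carbon is of no consequence for the next steps.

Step 19
Reactants: 30 O7 2-bromopropanoate dithiane
Product: 31 C8 ketone (O7 2-bromopropanoate, O9 TBS, C16 OPMB)
Conditions: MeI (excess), CaCO3, MeCN/H2O 9:1, 40 °C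
Reagents that add atoms: water, O
Why: S-Methylation and hydrolysis unmask the dithiane under buffered, near-neutral conditions, which should spare the acidic C7–H, the acetonide, the silyl ether and the PMB ether; any bromide/iodide exchange at the ester alpha carbon would not matter.

Step 20
Reactants: 31 C8 ketone bromopropanoate
Product: 33 seco gamma-lactone (C7–O–C19(=O)–C17(Me)–C8(OH) ring closed; C9 trans to C6; C17 methyl cis to 8-OH), via ethylzinc enolate 32 (not isolated)
Conditions: Et2Zn (2.2 equiv), RhCl(PPh3)3 (5 mol %), THF, 0 °C; aq. NH4Cl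
Reagents that add atoms: none
Why: In the rhodium-catalysed Reformatsky reaction both bromide epimers converge on one zinc enolate, which closes the five-membered ring onto the C8 ketone (C8–C17 bond); bulky C9 should turn away from the C6 alkynyl group (C9 trans to C6, 8-OH cis to C6) and the C17 methyl should take the face away from C9, which is also the thermodynamically preferred, epimerisable arrangement.

Step 21
Reactants: 33 seco gamma-lactone PMB ether
Product: 34 C16 propargylic alcohol
Conditions: DDQ, CH2Cl2/pH 7 buffer, 0 °C to rt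
Reagents that add atoms: none
Why: Oxidative cleavage of the electron-rich PMB ether by DDQ under buffered conditions should leave the alkenes, acetonide, silyl ether and lactone untouched.

Step 22
Reactants: 34 C16 propargylic alcohol
Product: 35 (Z)-C5 tributylstannyl alkene (tin on C5 cis to C7; H on C6)
Conditions: Bu3SnH (1.2 equiv), [Cp*RuCl]4 (2.5 mol %), CH2Cl2, rt
Reagents that add atoms: tributyltin hydride, CCCC[SnH](CCCC)CCCC
Why: In the hydroxyl-directed ruthenium-catalysed trans-hydrostannation the free propargylic C16 hydroxyl binds the chloride ligand and steers tin to the proximal carbon C5, and trans delivery of H and Sn puts tin cis to C7, the geometry the ring alkene needs.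

Step 23
Reactants: 35 (Z)-C5 tributylstannyl alkene
Product: 36 (Z)-C5 iodoalkene (iodine cis to C7)
Conditions: iodine (1.05 equiv), CH2Cl2, 0 °C; aq. Na2S2O3
Reagents that add atoms: iodine, [I][I]
Why: Iododestannylation is an ipso substitution that proceeds with retention of alkene geometry and is much faster than any reaction of iodine with the other alkenes.

Step 24
Reactants: 36 (Z)-C5 iodoalkene
Product: 38 protected ten-membered carbocycle (C4–C5 bond formed; free C16 and C8 hydroxyls; O9 TBS; 2,14-acetonide), via B-alkyl borane 37 (not isolated)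
Conditions: 9-BBN dimer (excess), THF, rt; H2O; then slow addition to PdCl2(dppf) (20 mol %), AsPh3, Cs2CO3, DMF/THF/H2O, 50 °C, high dilution; mildly acidic work-up
Reagents that add atoms: none
Why: 9-BBN hydroborates only the monosubstituted C3=C4 alkene at the terminal carbon, and the intramolecular B-alkyl Suzuki–Miyaura coupling (zerovalent palladium inserting into the C5–I bond, base-assisted transmetalation, reductive elimination) should close the ten-membered ring at C4–C5 with retention of the alkene geometry, with high dilution favouring the ring over oligomers.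

Step 25
Reactants: 38 protected ten-membered carbocycle
Product: 39 2,14,16-triol (8-OH free, O9 TBS)
Conditions: AcOH/H2O 4:1, 40 °C
Reagents that add atoms: none
Why: Aqueous acetic acid hydrolyses the 1,3-dioxane acetonide, while the hindered secondary silyl ether at C9 should survive.

Step 26
Reactants: 39 2,14,16-triol
Product: 40 2,14,16-triacetate 9-silyl ether (8-OH free)
Conditions: Ac2O, pyridine, DMAP (cat.), CH2Cl2, rt
Reagents that add atoms: acetic anhydride, CC(=O)OC(C)=O
Why: DMAP-catalysed acetylation should take the primary C16 and the secondary C2 and C14 hydroxyls, while the tertiary C8 hydroxyl is too hindered under these conditions and O9 is still silylated.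

Step 27
Reactants: 40 2,14,16-triacetate 9-silyl ether
Product: 41 target CNP0322315.2
Conditions: HF·pyridine, THF/pyridine, 0 °C to rt
Reagents that add atoms: none
Why: Fluoride-driven desilylation under mildly acidic conditions frees the C9 hydroxyl without the acetyl migration or lactone opening that a basic fluoride source could cause.

**Compound list**
1 | 2,6-dimethylbenzoic acid | Cc1cccc(C)c1C(=O)O | starting material
2 | 2,6-dimethyl-3-nitrobenzoic acid | Cc1ccc([N+](=O)[O-])c(C)c1C(=O)O | intermediate
3 | 3-amino-2,6-dimethylbenzoic acid | Cc1ccc(N)c(C)c1C(=O)O | intermediate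
4 | 3-carboxy-2,4-dimethylbenzenediazonium hydrogensulfate | Cc1ccc([N+]#N)c(C)c1C(=O)O.OS(=O)(=O)[O-] | intermediate (not isolated)
5 | 3-hydroxy-2,6-dimethylbenzoic acid | Cc1ccc(O)c(C)c1C(=O)O | intermediate
6 | tert-butyldimethylsilyl 3-(tert-butyldimethylsilyloxy)-2,6-dimethylbenzoate | Cc1ccc(O[Si](C)(C)C(C)(C)C)c(C)c1C(=O)O[Si](C)(C)C(C)(C)C | intermediate (not isolated)
7 | 3-(tert-butyldimethylsilyloxy)-2,6-dimethylbenzoic acid | Cc1ccc(O[Si](C)(C)C(C)(C)C)c(C)c1C(=O)O | intermediate
8 | dilithium carboxylate dienolate of the reduced ring (exocyclic ene-diolate on the 2,5-diene) | [Li+].[Li+].[O-]C([O-])=C1C(C)=CCC(O[Si](C)(C)C(C)(C)C)=C1C | intermediate (not isolated)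
9 | racemic 3-(tert-butyldimethylsilyloxy)-2,6-dimethylcyclohexa-2,5-diene-1-carboxylic acid | OC(=O)C1C(C)=CCC(O[Si](C)(C)C(C)(C)C)=C1C | intermediate
10 | 1-phenylethylammonium (1S)-3-(tert-butyldimethylsilyloxy)-2,6-dimethylcyclohexa-2,5-diene-1-carboxylate (one amine enantiomer; the SMILES here and in step 6 omit its configuration) | [O-]C(=O)[C@H]1C(C)=CCC(O[Si](C)(C)C(C)(C)C)=C1C.CC([NH3+])c1ccccc1 | intermediate
11 | (1S)-3-(tert-butyldimethylsilyloxy)-2,6-dimethylcyclohexa-2,5-diene-1-carboxylic acid | OC(=O)[C@H]1C(C)=CCC(O[Si](C)(C)C(C)(C)C)=C1C | intermediate (not isolated)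
12 | methyl (1S)-3-(tert-butyldimethylsilyloxy)-2,6-dimethylcyclohexa-2,5-diene-1-carboxylate | COC(=O)[C@H]1C(C)=CCC(O[Si](C)(C)C(C)(C)C)=C1C | intermediate
13 | acrolein (C2 to C4) | C=CC=O | starting material
14 | methyl (1S,6S)-6-[(1R)-1-hydroxyprop-2-en-1-yl]-2,6-dimethyl-5-oxocyclohex-2-ene-1-carboxylate | COC(=O)[C@H]1C(C)=CCC(=O)[C@]1(C)[C@H](O)C=C | intermediate
15 | O2-diethylboryl chelate of 14 | COC(=O)[C@H]1C(C)=CCC(=O)[C@]1(C)[C@H](OB(CC)CC)C=C | intermediate (not isolated)
16 | methyl (1S,5S,6R)-5-hydroxy-6-[(1R)-1-hydroxyprop-2-en-1-yl]-2,6-dimethylcyclohex-2-ene-1-carboxylate (2,14-syn-diol) | COC(=O)[C@H]1C(C)=CC[C@H](O)[C@]1(C)[C@H](O)C=C | intermediate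
17 | 2,14-O-isopropylidene acetal of 16 (methyl ester) | COC(=O)[C@H]1C(C)=CC[C@H](OC2(C)C)[C@]1(C)[C@H](O2)C=C | intermediate
18 | C9 primary alcohol of the acetonide-protected ring A | OC[C@H]1C(C)=CC[C@H](OC2(C)C)[C@]1(C)[C@H](O2)C=C | intermediate
19 | C9 aldehyde of the acetonide-protected ring A | O=C[C@H]1C(C)=CC[C@H](OC2(C)C)[C@]1(C)[C@H](O2)C=C | intermediate
20 | ethyl 1,3-dithiane-2-carboxylate (C8 and C7) | CCOC(=O)C1SCCCS1 | starting material
21 | lithium enolate of 20 | [Li+].CCOC([O-])=C1SCCCS1 | intermediate (not isolated)
22 | (9R)-C9 carbinol, C8 as 1,3-dithiane, C7 as ethyl ester | CCOC(=O)C1(SCCCS1)[C@H](O)[C@H]2C(C)=CC[C@H](OC3(C)C)[C@]2(C)[C@H](O3)C=C | intermediate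
23 | O9 tert-butyldimethylsilyl ether of 22 | CCOC(=O)C1(SCCCS1)[C@H](O[Si](C)(C)C(C)(C)C)[C@H]2C(C)=CC[C@H](OC3(C)C)[C@]2(C)[C@H](O3)C=C | intermediate
24 | C7 N-methoxy-N-methylamide of 23 | CON(C)C(=O)C1(SCCCS1)[C@H](O[Si](C)(C)C(C)(C)C)[C@H]2C(C)=CC[C@H](OC3(C)C)[C@]2(C)[C@H](O3)C=C | intermediate
25 | 4-methoxybenzyl propargyl ether (C6, C5, C16) | C#CCOCc1ccc(OC)cc1 | starting material
26 | lithium acetylide of 25 | [Li+].[C-]#CCOCc1ccc(OC)cc1 | intermediate (not isolated)
27 | C7 ynone (C16 OPMB, C8 dithiane, O9 TBS) | COc1ccc(COCC#CC(=O)C2(SCCCS2)[C@H](O[Si](C)(C)C(C)(C)C)[C@H]3C(C)=CC[C@H](OC4(C)C)[C@]3(C)[C@H](O4)C=C)cc1 | intermediate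
28 | (7S)-propargylic alcohol | COc1ccc(COCC#C[C@H](O)C2(SCCCS2)[C@H](O[Si](C)(C)C(C)(C)C)[C@H]3C(C)=CC[C@H](OC4(C)C)[C@]3(C)[C@H](O4)C=C)cc1 | intermediate
29 | 2-bromopropanoyl bromide, racemic (C17, C18, C19) | CC(Br)C(Br)=O | starting material
30 | O7 2-bromopropanoate of 28 (epimers at the bromide carbon) | COc1ccc(COCC#C[C@H](OC(=O)C(C)Br)C2(SCCCS2)[C@H](O[Si](C)(C)C(C)(C)C)[C@H]3C(C)=CC[C@H](OC4(C)C)[C@]3(C)[C@H](O4)C=C)cc1 | intermediate
31 | C8 ketone carrying the O7 2-bromopropanoate | COc1ccc(COCC#C[C@H](OC(=O)C(C)Br)C(=O)[C@H](O[Si](C)(C)C(C)(C)C)[C@H]2C(C)=CC[C@H](OC3(C)C)[C@]2(C)[C@H](O3)C=C)cc1 | intermediate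
32 | ethylzinc enolate of the O7 propanoate (enolate geometry not defined) | COc1ccc(COCC#C[C@H](OC(=CC)O[Zn]CC)C(=O)[C@H](O[Si](C)(C)C(C)(C)C)[C@H]2C(C)=CC[C@H](OC3(C)C)[C@]2(C)[C@H](O3)C=C)cc1 | intermediate (not isolated)
33 | seco 8-hydroxy-17-methyl gamma-lactone (C16 OPMB) | COc1ccc(COCC#C[C@@H]2OC(=O)[C@H](C)[C@@]2(O)[C@H](O[Si](C)(C)C(C)(C)C)[C@H]3C(C)=CC[C@H](OC4(C)C)[C@]3(C)[C@H](O4)C=C)cc1 | intermediate
34 | C16 propargylic alcohol of the seco lactone | OCC#C[C@@H]1OC(=O)[C@H](C)[C@@]1(O)[C@H](O[Si](C)(C)C(C)(C)C)[C@H]2C(C)=CC[C@H](OC3(C)C)[C@]2(C)[C@H](O3)C=C | intermediate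
35 | (Z)-C5 tributylstannyl alkene (tin cis to C7) | OC/C(=C/[C@@H]1OC(=O)[C@H](C)[C@@]1(O)[C@H](O[Si](C)(C)C(C)(C)C)[C@H]2C(C)=CC[C@H](OC3(C)C)[C@]2(C)[C@H](O3)C=C)[Sn](CCCC)(CCCC)CCCC | intermediate
36 | (Z)-C5 iodoalkene (iodine cis to C7) | OC/C(I)=C/[C@@H]1OC(=O)[C@H](C)[C@@]1(O)[C@H](O[Si](C)(C)C(C)(C)C)[C@H]2C(C)=CC[C@H](OC3(C)C)[C@]2(C)[C@H](O3)C=C | intermediate
37 | C4 B-alkyl-9-BBN of 36 (C16 hydroxyl as its 9-BBN borinate) | O(B1C2CCCC1CCC2)C/C(I)=C/[C@@H]3OC(=O)[C@H](C)[C@@]3(O)[C@H](O[Si](C)(C)C(C)(C)C)[C@H]4C(C)=CC[C@H](OC5(C)C)[C@]4(C)[C@H](O5)CCB6C7CCCC6CCC7 | intermediate (not isolated)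
38 | protected ten-membered carbocycle (16-OH, 8-OH free; O9 TBS; 2,14-acetonide) | OC/C1=C/[C@@H]2OC(=O)[C@H](C)[C@@]2(O)[C@H](O[Si](C)(C)C(C)(C)C)[C@H]2C(C)=CC[C@H](OC3(C)C)[C@]2(C)[C@H](O3)CC1 | intermediate
39 | 2,14,16-triol (8-OH free, O9 TBS) | OC/C1=C/[C@@H]2OC(=O)[C@H](C)[C@@]2(O)[C@H](O[Si](C)(C)C(C)(C)C)[C@H]2C(C)=CC[C@H](O)[C@]2(C)[C@H](O)CC1 | intermediate
40 | 2,14,16-triacetate 9-silyl ether | CC(=O)OC/C1=C/[C@@H]2OC(=O)[C@H](C)[C@@]2(O)[C@H](O[Si](C)(C)C(C)(C)C)[C@H]2C(C)=CC[C@H](OC(C)=O)[C@]2(C)[C@H](OC(C)=O)CC1 | intermediate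
41 | CNP0322315.2 (2,14,16-triacetoxy-8,9-dihydroxy briarane 19,7-lactone, 5,11-diene) | CC(=O)OC/C1=C/[C@@H]2OC(=O)[C@H](C)[C@@]2(O)[C@H](O)[C@H]2C(C)=CC[C@H](OC(C)=O)[C@]2(C)[C@H](OC(C)=O)CC1 | target

**Totals**
Total step count: 27. Longest linear sequence: 27 steps (1 to 41); compounds 13, 20, 25 and 29 are bought.

**Three steps most likely to fail**

1. Step 24 (macrocyclisation). Closing a ten-membered ring is entropically and transannularly costly, so the alkylborane may be lost by protodeboronation, the alkylpalladium intermediate may suffer beta-hydride elimination, or intermolecular coupling may give oligomers. The fallback sets out from 36 and comes back at 38. Stille coupling of 36 with tributyl(vinyl)stannane (Pd(PPh3)4, CuI, DMF) would give the 5-vinyl triene F1 with retention of geometry. Ring-closing metathesis between the C2 vinyl group and the new vinyl group (second-generation Hoveyda–Grubbs catalyst, toluene, high dilution, 80 °C) would give the ten-membered 3,5-diene F2. Diimide F3, generated from 2-nitrobenzenesulfonylhydrazide and Et3N, should then saturate only the disubstituted C3=C4 alkene and leave the trisubstituted C5=C6 and C11=C12 alkenes, giving 38.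

2. Step 8 (aldol). The open transition state may give poor simple diastereoselection at C2, some electrophile may enter on the ester face of C1, and conjugate addition to acrolein may compete with 1,2-addition. The fallback sets out from 14 as obtained (both C2 epimers) and comes back at 14. Dess–Martin oxidation of the mixture would give the 2,14-dione F4, whose quaternary C1 cannot enolise. The vinyl ketone would then be reduced under reagent control with (S)-2-methyl-CBS-oxazaborolidine and catecholborane at −78 °C (tertiary alkyl as the large group, vinyl as the small one), which should return the 2R alcohol 14; the conjugated carbonyl is expected to react before the hindered ring ketone. This corrects C2 only; material of the wrong C1 configuration would be removed by chromatography.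

3. Step 13 (dithiane ester addition). The stabilised, hindered enolate may add reversibly, so retro-aldol cleavage, erosion of the Felkin–Anh selectivity and base-induced epimerisation or conjugation of the aldehyde at C10 may all occur. The fallback sets out from 19 and comes back at 23. 1,3-Dithiane deprotonated with n-BuLi gives 2-lithio-1,3-dithiane F5, a non-stabilised nucleophile that should add irreversibly to 19 at −78 °C to give the dithianyl carbinol F6. Silylation (TBSOTf, 2,6-lutidine) would give the silyl ether F7. A second metalation at C8 (t-BuLi, THF/HMPA, −78 °C) would give the C8-lithio dithiane F8, and C-acylation with ethyl chloroformate would give 23.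

**Further compounds**
F1 | step 24 | 5-vinyl triene (Stille product of 36) | OC/C(C=C)=C/[C@@H]1OC(=O)[C@H](C)[C@@]1(O)[C@H](O[Si](C)(C)C(C)(C)C)[C@H]2C(C)=CC[C@H](OC3(C)C)[C@]2(C)[C@H](O3)C=C
F2 | step 24 | ten-membered 3,5-diene (ring cis C3=C4) | OC/C1=C/[C@@H]2OC(=O)[C@H](C)[C@@]2(O)[C@H](O[Si](C)(C)C(C)(C)C)[C@H]2C(C)=CC[C@H](OC3(C)C)[C@]2(C)[C@H](O3)/C=C\1
F3 | step 24 | diimide | N=N
F4 | step 8 | 2,14-dione (methyl 6-acryloyl-2,6-dimethyl-5-oxocyclohex-2-ene-1-carboxylate, C1 and C10 as in 14) | COC(=O)[C@H]1C(C)=CCC(=O)[C@]1(C)C(=O)C=C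
F5 | step 13 | 2-lithio-1,3-dithiane | [Li]C1SCCCS1
F6 | step 13 | dithianyl carbinol (C9 carbinol, C8 as dithiane CH) | S1CCCSC1[C@H](O)[C@H]2C(C)=CC[C@H](OC3(C)C)[C@]2(C)[C@H](O3)C=C
F7 | step 13 | O9 tert-butyldimethylsilyl ether of F6 | S1CCCSC1[C@H](O[Si](C)(C)C(C)(C)C)[C@H]2C(C)=CC[C@H](OC3(C)C)[C@]2(C)[C@H](O3)C=C
F8 | step 13 | C8-lithio dithiane from F7 | [Li]C1(SCCCS1)[C@H](O[Si](C)(C)C(C)(C)C)[C@H]2C(C)=CC[C@H](OC3(C)C)[C@]2(C)[C@H](O3)C=C
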